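**Retrosynthetic overview**

1. Ring B (C1' with the ether O, C2'–H, C3'–CH3, C4'–H, C5'–OH, C6'–CO2H) is built on the ring A oxygen, not coupled to it. The O–C1'≡C2'–H unit is an aryl ethynyl ether, and C3'–C6' are C6–C3 of a 4-acetoxy-6-methyl-2-pyrone-3-carboxylate.
2. Key disconnection: bonds C1'–C6' and C2'–C3' by [4+2] addition of ynol ether 15 to pyrone 21 with loss of CO2. Ring B is the only ring formed and it is formed last; ring A is carried from the start.
3. Ring A: 2-chlororesorcinol → formylation → MOM/Me differentiation of the two OH → CHO to OH (Baeyer–Villiger) → ortho-formylation, oxidation, esterification → salicylate 11 → vinyl ether → bromovinyl ether → ethynyl ether 15.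
4. Pyrone: di-tert-butyl malonate + acetylketene (from the dioxinone) → hydroxypyrone 20 → acetate 21.
5. End game: methanolysis of the acetate, then acid removes the tert-butyl ester and the MOM ether.

Key step: step 13

Remark: the target has no stereocentre. The ethynyl ether is reached through a 2-bromovinyl ether and a silylamide base, because organolithium routes to ynol ethers would attack the methyl ester and phenols tend to add across bromoalkynes instead of being O-alkynylated.

**Route**

Step 1
Reactants: 1 2-chlororesorcinol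
Product: 3 3-chloro-2,4-dihydroxybenzaldehyde, via aryl iminium chloride 2 (not isolated)
Conditions: POCl3, DMF, MeCN, 0 °C → rt; then H2O, 50 °C
Reagents that add atoms: N,N-dimethylformamide CN(C)C=O (formyl carbon); water O (formyl oxygen)
Why: Vilsmeier–Haack formylation, in which the chloroiminium ion attacks the position ortho to one hydroxyl and para to the other (the two such positions are equivalent by symmetry) and water hydrolyses iminium salt 2 to the aldehyde.

Step 2
Reactants: 3 3-chloro-2,4-dihydroxybenzaldehyde
Product: 4 3-chloro-2-hydroxy-4-(methoxymethoxy)benzaldehyde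
Conditions: MOMCl (1.05 equiv), i-Pr2NEt, CH2Cl2, 0 °C
Reagents that add atoms: chloromethyl methyl ether COCCl
Why: Selective O-alkylation (acetal ether formation), since the 4-OH para to the formyl group is the more acidic and is free, whereas the 2-OH is hydrogen-bonded to the aldehyde and flanked on both sides.

Step 3
Reactants: 4 3-chloro-2-hydroxy-4-(methoxymethoxy)benzaldehyde
Product: 5 3-chloro-2-methoxy-4-(methoxymethoxy)benzaldehyde
Conditions: MeI, K2CO3, DMF, rt
Reagents that add atoms: iodomethane CI
Why: Williamson ether synthesis, in which carbonate deprotonates the remaining chelated phenol and MeI methylates it while the MOM ether and the aldehyde are inert.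

Step 4
Reactants: 5 3-chloro-2-methoxy-4-(methoxymethoxy)benzaldehyde
Product: 7 3-chloro-2-methoxy-4-(methoxymethoxy)phenol, via aryl formate 6 (not isolated)
Conditions: mCPBA, CH2Cl2, 0 °C → rt; then K2CO3, MeOH, rt
Reagents that add atoms: 3-chloroperoxybenzoic acid OOC(=O)c1cccc(Cl)c1
Why: Baeyer–Villiger (Dakin-type) oxidation, in which the electron-rich aryl group with ortho-methoxy and para-alkoxy donors migrates in preference to hydrogen to give formate 6, which mild methanolysis cleaves to the phenol.

Step 5
Reactants: 7 3-chloro-2-methoxy-4-(methoxymethoxy)phenol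
Product: 9 4-chloro-2-hydroxy-3-methoxy-5-(methoxymethoxy)benzaldehyde, via salicyl alcohol 8 (not isolated)
Conditions: MgCl2, Et3N, (CH2O)n, MeCN, reflux; cold dilute HCl work-up
Reagents that add atoms: formaldehyde (as paraformaldehyde) C=O
Why: Magnesium-mediated ortho-formylation of a phenol (Casnati–Skattebøl), in which the magnesium phenoxide delivers formaldehyde only to the single free ortho position and salicyl alcohol 8 is oxidised to the aldehyde by hydride transfer to a second formaldehyde.

Step 6
Reactants: 9 4-chloro-2-hydroxy-3-methoxy-5-(methoxymethoxy)benzaldehyde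
Product: 10 4-chloro-2-hydroxy-3-methoxy-5-(methoxymethoxy)benzoic acid
Conditions: NaClO2, NaH2PO4, 2-methyl-2-butene, t-BuOH/H2O, rt
Reagents that add atoms: sodium chlorite [Na+].[O-]Cl=O
Why: Pinnick oxidation converts the aldehyde to the acid under buffered conditions mild enough for the MOM ether, with 2-methyl-2-butene scavenging HOCl so that the electron-rich ring is not chlorinated.

Step 7
Reactants: 10 4-chloro-2-hydroxy-3-methoxy-5-(methoxymethoxy)benzoic acid
Product: 11 methyl 4-chloro-2-hydroxy-3-methoxy-5-(methoxymethoxy)benzoate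
Conditions: MeI, KHCO3, DMF, rt
Reagents that add atoms: iodomethane CI
Why: Carboxylate O-alkylation (SN2), since KHCO3 ionises only the carboxylic acid and the hydrogen-bonded phenol stays free.

Step 8
Reactants: 11 methyl 4-chloro-2-hydroxy-3-methoxy-5-(methoxymethoxy)benzoate
Product: 12 methyl 4-chloro-3-methoxy-5-(methoxymethoxy)-2-(vinyloxy)benzoate
Conditions: Cu(OAc)2 (1 equiv, divalent copper), 2,4,6-trivinylcyclotriboroxane–pyridine complex, pyridine, CH2Cl2, air, rt
Reagents that add atoms: 2,4,6-trivinylcyclotriboroxane–pyridine complex C=CB1OB(C=C)OB(C=C)O1.c1ccncc1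
Why: Chan–Lam-type oxidative O-vinylation, in which the phenoxide and a vinyl group from boron meet on copper and reductive elimination forms the aryl vinyl ether under near-neutral conditions that spare the ester and the MOM ether.

Step 9
Reactants: 12 methyl 4-chloro-3-methoxy-5-(methoxymethoxy)-2-(vinyloxy)benzoate
Product: 14 methyl 2-[(Z)-2-bromovinyloxy]-4-chloro-3-methoxy-5-(methoxymethoxy)benzoate, via 1,2-dibromoethyl ether 13 (not isolated)
Conditions: Br2 (1.0 equiv), CH2Cl2, −78 °C; then i-Pr2NEt, −78 °C → rt
Reagents that add atoms: bromine BrBr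
Why: Electrophilic bromine addition to the enol ether, far faster than ring bromination at −78 °C, followed by amine-induced dehydrobromination of the α-bromo ether is the classical route to β-bromovinyl ethers, and any E isomer formed beside the Z isomer is equally usable in the next step.

Step 10
Reactants: 14 methyl 2-[(Z)-2-bromovinyloxy]-4-chloro-3-methoxy-5-(methoxymethoxy)benzoate
Product: 15 methyl 4-chloro-2-(ethynyloxy)-3-methoxy-5-(methoxymethoxy)benzoate
Conditions: KN(SiMe3)2 (2.2 equiv), THF, −78 °C; aq. NH4Cl at −78 °C; kept cold in solution and used at once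
Reagents that add atoms: none
Why: Base-induced dehydrobromination (anti-elimination from the Z isomer, α-elimination with 1,2-hydrogen shift from any E isomer) is the classical route to aryloxyacetylenes, and a non-nucleophilic silylamide is chosen so that the methyl ester is not attacked.

Step 11
Reactants: 16 di-tert-butyl malonate; 17 2,2,6-trimethyl-4H-1,3-dioxin-4-one
Product: 20 tert-butyl 4-hydroxy-6-methyl-2-oxo-2H-pyran-3-carboxylate, via acetylketene 18 (not isolated), via acylmalonate 19 (not isolated)
Conditions: NaH (1 equiv), toluene, 0 °C → rt; then 17, 110 °C; cold 1 M HCl work-up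
Reagents that add atoms: none
Why: C-Acetoacetylation and lactonisation, in which thermolysis of 17 releases acetylketene 18, sodium malonate is C-acylated to 19, and the enol oxygen of the new ketone closes the pyrone on one ester with loss of tert-butanol, the known route from malonates and diketene equivalents to 3-alkoxycarbonyl-4-hydroxy-6-methyl-2-pyrones.

Step 12
Reactants: 20 tert-butyl 4-hydroxy-6-methyl-2-oxo-2H-pyran-3-carboxylate
Product: 21 tert-butyl 4-acetoxy-6-methyl-2-oxo-2H-pyran-3-carboxylate
Conditions: Ac2O, pyridine, CH2Cl2, 0 °C; non-aqueous isolation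
Reagents that add atoms: acetic anhydride CC(=O)OC(C)=O
Why: O-Acylation of the acidic vinylogous-acid hydroxyl gives the enol acetate, which weakens the donor at C4 and removes the enol hydrogen through which the tert-butyl ester could be lost on heating.

Step 13
Reactants: 15 methyl 4-chloro-2-(ethynyloxy)-3-methoxy-5-(methoxymethoxy)benzoate; 21 tert-butyl 4-acetoxy-6-methyl-2-oxo-2H-pyran-3-carboxylate
Product: 23 tert-butyl 2-acetoxy-6-[3-chloro-2-methoxy-6-(methoxycarbonyl)-4-(methoxymethoxy)phenoxy]-4-methylbenzoate, via bicyclic lactone 22 (not isolated)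
Conditions: 21 (2 equiv), degassed toluene (about 1 M), 120 °C, sealed tube
Reagents that add atoms: none
Why: Proposed new method: the ynol ether HOMO and the LUMO of the ester-activated pyrone should combine in a strongly asynchronous inverse-electron-demand [4+2] addition, in which the unsubstituted alkyne carbon bonds first to pyrone C6 and the developing aryloxy-stabilised cationic carbon is captured by the malonate-like C3 to give the 2-oxabicyclo[2.2.2]octadienone 22. Retro-[4+2] loss of CO2 from 22 should be fast at this temperature and gives ring B already aromatic, because an alkyne was used and no elimination or oxidation is needed. The closest known reaction type is the thermal cycloaddition with decarboxylation of 3-alkoxycarbonyl-2-pyrones with ynamines and ketene acetals to give benzoates; an aryl ynol ether is a weaker donor, hence the higher temperature and the excess of pyrone. Ring B is closed by intermolecular six-membered [4+2] ring formation (bonds C1'–C6' and C2'–C3') followed by extrusion of the lactone bridge, and no stereocentre remains because the two bridgehead centres of racemic 22 are destroyed on aromatisation. The step needs one regiochemistry, the aryloxy carbon next to the ester-bearing carbon, and the matched polarity of the partners secures it (donor oxygen on the alkyne carbon that meets C3, electrophilic C6 for the small CH terminus, which also suits the methyl group on C6). The acetoxy group at pyrone C4 is a poor donor and keeps the diene electron-poor, and it later becomes the C5' hydroxyl.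

Step 14
Reactants: 23 tert-butyl 2-acetoxy-6-[3-chloro-2-methoxy-6-(methoxycarbonyl)-4-(methoxymethoxy)phenoxy]-4-methylbenzoate
Product: 24 tert-butyl 2-[3-chloro-2-methoxy-6-(methoxycarbonyl)-4-(methoxymethoxy)phenoxy]-6-hydroxy-4-methylbenzoate
Conditions: K2CO3 (cat.), MeOH, 0 °C → rt
Reagents that add atoms: none
Why: Transesterification (methanolysis) of the aryl acetate is much faster than attack on the hindered tert-butyl ester, and the ring A methyl ester is unchanged by methoxide.

Step 15
Reactants: 24 tert-butyl 2-[3-chloro-2-methoxy-6-(methoxycarbonyl)-4-(methoxymethoxy)phenoxy]-6-hydroxy-4-methylbenzoate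
Product: 25 2-[3-chloro-4-hydroxy-2-methoxy-6-(methoxycarbonyl)phenoxy]-6-hydroxy-4-methylbenzoic acid
Conditions: CF3CO2H/CH2Cl2 (1:3), H2O (5 equiv), 0 °C → rt
Reagents that add atoms: none
Why: Acidolysis, in which trifluoroacetic acid cleaves the tert-butyl ester by loss of isobutene and the MOM acetal by hydrolysis while the methyl ester, the methyl ether, the aryl chloride and the diaryl ether are stable.

**Compound list**

1 | 2-chlororesorcinol | Oc1cccc(O)c1Cl | starting material
2 | (3-chloro-2,4-dihydroxybenzylidene)dimethyliminium chloride (not isolated) | C[N+](C)=Cc1ccc(O)c(Cl)c1O.[Cl-] | intermediate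
3 | 3-chloro-2,4-dihydroxybenzaldehyde | O=Cc1ccc(O)c(Cl)c1O | intermediate
4 | 3-chloro-2-hydroxy-4-(methoxymethoxy)benzaldehyde | O=Cc1ccc(OCOC)c(Cl)c1O | intermediate
5 | 3-chloro-2-methoxy-4-(methoxymethoxy)benzaldehyde | O=Cc1ccc(OCOC)c(Cl)c1OC | intermediate
6 | 3-chloro-2-methoxy-4-(methoxymethoxy)phenyl formate (not isolated) | O=COc1ccc(OCOC)c(Cl)c1OC | intermediate
7 | 3-chloro-2-methoxy-4-(methoxymethoxy)phenol | Oc1ccc(OCOC)c(Cl)c1OC | intermediate
8 | 3-chloro-6-(hydroxymethyl)-2-methoxy-4-(methoxymethoxy)phenol (as its magnesium salt, not isolated) | OCc1cc(OCOC)c(Cl)c(OC)c1O | intermediate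
9 | 4-chloro-2-hydroxy-3-methoxy-5-(methoxymethoxy)benzaldehyde | O=Cc1cc(OCOC)c(Cl)c(OC)c1O | intermediate
10 | 4-chloro-2-hydroxy-3-methoxy-5-(methoxymethoxy)benzoic acid | OC(=O)c1cc(OCOC)c(Cl)c(OC)c1O | intermediate
11 | methyl 4-chloro-2-hydroxy-3-methoxy-5-(methoxymethoxy)benzoate | COC(=O)c1cc(OCOC)c(Cl)c(OC)c1O | intermediate
12 | methyl 4-chloro-3-methoxy-5-(methoxymethoxy)-2-(vinyloxy)benzoate | COC(=O)c1cc(OCOC)c(Cl)c(OC)c1OC=C | intermediate
13 | methyl 4-chloro-2-(1,2-dibromoethoxy)-3-methoxy-5-(methoxymethoxy)benzoate (racemic, not isolated) | COC(=O)c1cc(OCOC)c(Cl)c(OC)c1OC(Br)CBr | intermediate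
14 | methyl 2-[(Z)-2-bromovinyloxy]-4-chloro-3-methoxy-5-(methoxymethoxy)benzoate (Z expected to predominate) | COC(=O)c1cc(OCOC)c(Cl)c(OC)c1O/C=C\Br | intermediate
15 | methyl 4-chloro-2-(ethynyloxy)-3-methoxy-5-(methoxymethoxy)benzoate | COC(=O)c1cc(OCOC)c(Cl)c(OC)c1OC#C | intermediate
16 | di-tert-butyl malonate | CC(C)(C)OC(=O)CC(=O)OC(C)(C)C | starting material
17 | 2,2,6-trimethyl-4H-1,3-dioxin-4-one | CC1=CC(=O)OC(C)(C)O1 | starting material
18 | acetylketene (not isolated) | CC(=O)C=C=O | intermediate
19 | di-tert-butyl 2-(3-oxobutanoyl)malonate (as its sodium enolate, not isolated) | CC(=O)CC(=O)C(C(=O)OC(C)(C)C)C(=O)OC(C)(C)C | intermediate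
20 | tert-butyl 4-hydroxy-6-methyl-2-oxo-2H-pyran-3-carboxylate | CC1=CC(O)=C(C(=O)OC(C)(C)C)C(=O)O1 | intermediate
21 | tert-butyl 4-acetoxy-6-methyl-2-oxo-2H-pyran-3-carboxylate | CC(=O)OC1=C(C(=O)OC(C)(C)C)C(=O)OC(C)=C1 | intermediate
22 | tert-butyl 5-acetoxy-7-[3-chloro-2-methoxy-6-(methoxycarbonyl)-4-(methoxymethoxy)phenoxy]-1-methyl-3-oxo-2-oxabicyclo[2.2.2]octa-5,7-diene-4-carboxylate (racemic, bridgehead configuration fixed by the bicycle, not isolated) | CC12OC(=O)C(C(=O)OC(C)(C)C)(C(OC(C)=O)=C1)C(Oc1c(C(=O)OC)cc(OCOC)c(Cl)c1OC)=C2 | intermediate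
23 | tert-butyl 2-acetoxy-6-[3-chloro-2-methoxy-6-(methoxycarbonyl)-4-(methoxymethoxy)phenoxy]-4-methylbenzoate | COC(=O)c1cc(OCOC)c(Cl)c(OC)c1Oc1cc(C)cc(OC(C)=O)c1C(=O)OC(C)(C)C | intermediate
24 | tert-butyl 2-[3-chloro-2-methoxy-6-(methoxycarbonyl)-4-(methoxymethoxy)phenoxy]-6-hydroxy-4-methylbenzoate | COC(=O)c1cc(OCOC)c(Cl)c(OC)c1Oc1cc(C)cc(O)c1C(=O)OC(C)(C)C | intermediate
25 | 2-[3-chloro-4-hydroxy-2-methoxy-6-(methoxycarbonyl)phenoxy]-6-hydroxy-4-methylbenzoic acid | COC(=O)c1cc(O)c(Cl)c(OC)c1Oc1cc(C)cc(O)c1C(=O)O | target

**Step count**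

Total: 15 steps. Longest linear sequence: 13 steps (steps 1–10 and 13–15, from 2-chlororesorcinol).

**Steps most likely to fail**

1. Step 13 (proposed new method). The aryl ynol ether may be too weak a donor, so that thermal oligomerisation of the alkyne or acyl transfer from and decomposition of the acetoxypyrone outruns the cycloaddition. The fallback uses known chemistry only, sets out from 11 and returns at 25.
   - SNAr of the phenoxide of 11 on commercial 2,6-difluoro-4-methylbenzaldehyde (Cc1cc(F)c(C=O)c(F)c1; K2CO3, DMF, 70 °C) should give methyl 4-chloro-2-(3-fluoro-2-formyl-5-methylphenoxy)-3-methoxy-5-(methoxymethoxy)benzoate F1.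
   - A second SNAr with NaOMe in MeOH at 60 °C, which leaves the methyl ester unchanged, should give methyl 4-chloro-2-(2-formyl-3-methoxy-5-methylphenoxy)-3-methoxy-5-(methoxymethoxy)benzoate F2.
   - Pinnick oxidation (NaClO2, NaH2PO4, 2-methyl-2-butene) should give 2-[3-chloro-2-methoxy-6-(methoxycarbonyl)-4-(methoxymethoxy)phenoxy]-6-methoxy-4-methylbenzoic acid F3.
   - BCl3 in CH2Cl2 at −78 → 0 °C should then cleave the methyl ether held in a chelate with the neighbouring carboxyl group, together with the MOM ether, and leave the non-chelated ring A methyl ether, to give 25.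

2. Step 10. The intermediate potassium acetylide may add to the methyl ester, and the free ethynyl ether may oligomerise during isolation. The fallback sets out from 14 and returns at 15.
   - After the elimination with KN(SiMe3)2 at −78 °C the acetylide is silylated in the cold flask with Me3SiCl, which should give the storable methyl 4-chloro-3-methoxy-5-(methoxymethoxy)-2-{[(trimethylsilyl)ethynyl]oxy}benzoate F4, purified on neutral alumina.
   - K2CO3 in MeOH at 0 °C then liberates 15 directly before step 13.

3. Step 8. Copper-mediated vinyl transfer may stall on the hindered, hydrogen-bonded salicylate phenol and leave 11 unconverted. The fallback sets out from 11 and returns at 12.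
   - O-Alkylation with excess 1,2-dibromoethane (K2CO3, DMF, 60 °C) should give methyl 2-(2-bromoethoxy)-4-chloro-3-methoxy-5-(methoxymethoxy)benzoate F5.
   - E2 elimination with KOt-Bu in THF at 0 °C, with a short reaction time to avoid ester exchange, then gives 12.

**Further compounds**

F1 | step 13 | methyl 4-chloro-2-(3-fluoro-2-formyl-5-methylphenoxy)-3-methoxy-5-(methoxymethoxy)benzoate | COC(=O)c1cc(OCOC)c(Cl)c(OC)c1Oc1cc(C)cc(F)c1C=O
F2 | step 13 | methyl 4-chloro-2-(2-formyl-3-methoxy-5-methylphenoxy)-3-methoxy-5-(methoxymethoxy)benzoate | COC(=O)c1cc(OCOC)c(Cl)c(OC)c1Oc1cc(C)cc(OC)c1C=O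
F3 | step 13 | 2-[3-chloro-2-methoxy-6-(methoxycarbonyl)-4-(methoxymethoxy)phenoxy]-6-methoxy-4-methylbenzoic acid | COC(=O)c1cc(OCOC)c(Cl)c(OC)c1Oc1cc(C)cc(OC)c1C(=O)O
F4 | step 10 | methyl 4-chloro-3-methoxy-5-(methoxymethoxy)-2-{[(trimethylsilyl)ethynyl]oxy}benzoate | COC(=O)c1cc(OCOC)c(Cl)c(OC)c1OC#C[Si](C)(C)C
F5 | step 8 | methyl 2-(2-bromoethoxy)-4-chloro-3-methoxy-5-(methoxymethoxy)benzoate | COC(=O)c1cc(OCOC)c(Cl)c(OC)c1OCCBr
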